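**Plan**

- Retrosynthetic cuts, in order: the C8 acetate; the hydrogens at C9/C11 (and C1/C2); C8–C17 (methyl added to a ring B ketone); C9–C10 (closure of ring B); C8–C9 (acyl–alkynyl coupling). This leaves a ring A acid from (R)-α-ionone and a C6 alkynoate from methyl hydrogen (R)-3-methylglutarate.
- Forward: ring A is bought intact, the chain is joined at C8–C9 as an ynone, ring B is closed at C9–C10 by palladium-catalysed enyne cycloisomerization, then C17, the saturation and the acetate follow.
- Enabling feature: ring B is cis-fused to ring A, and the quaternary fusion carbon C10 (bearing C20) is bonded to C9 and has H-5 on the same face. In an α-ionone ring the C1=C10 double bond lies next to C5, so a chain anchored at C5 can deliver C9 to C10 only on the face of C6. That makes the quaternary centre and the cis fusion in one event, while a C8 carbonyl places palladium on C9.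
- Stereochemistry: C5 from (R)-α-ionone; C10 from C5 in the ring closure; C8 by methyl addition to the convex β face of the cis-fused ketone; C9 by hydroxyl-directed hydrogenation (H-9 syn to 8-OH); C13 from the glutarate half-ester.

Key step: step 7

Remark: labdane numbering is used for the bicyclic compounds (ring A = C1–C5, C10; ring B = C5–C10; C20 on C10, C17 on C8, side chain C11–C16 on C9; β = the face of C20); the target as drawn is (5R,8R,9R,10S,13S), that is, rings A and B are cis-fused (H-5 β), and (R)-α-ionone and methyl hydrogen (R)-3-methylglutarate are assumed to be purchasable in high enantiomeric purity.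

**Route**

Step 1
Reactants: 1 (R)-α-ionone
Product: 3 (R)-dihydro-α-ionone, via triethylsilyl enol ether 2 (not isolated)
Conditions: Et3SiH, RhCl(PPh3)3 (cat.), 50 °C; then K2CO3, MeOH, rt
Reagents that add atoms: none
Why: Rhodium-catalysed 1,4-hydrosilylation of the enone with a monohydrosilane (a known selective conjugate reduction of ionones) and methanolysis of the silyl enol ether should reduce only the C6=C7 bond, leaving the ring A alkene and the C5 centre untouched.

Step 2
Reactants: 3 (R)-dihydro-α-ionone
Product: 5 3-[(1R)-2,6,6-trimethylcyclohex-2-en-1-yl]propanoic acid, via trichloromethyl ketone 4 (not isolated)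
Conditions: NaOCl (aq.), NaOH, 1,4-dioxane, 0 °C to rt; Na2SO3; then HCl to pH 2
Reagents that add atoms: sodium hydroxide, [Na+].[OH-]
Why: Haloform reaction: exhaustive chlorination of the methyl group and hydroxide cleavage of the trichloromethyl ketone turn C8 into the acyl carbon needed for the ynone (C17 returns in step 8), and the hindered trisubstituted ring alkene is expected to survive alkaline hypochlorite.

Step 3
Reactants: 6 methyl hydrogen (R)-3-methylglutarate
Product: 8 methyl (3S)-5-hydroxy-3-methylpentanoate, via hydroxy acid 7 (not isolated)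
Conditions: LiBH4, THF, 0 °C to rt; then HCl in MeOH, rt; NaHCO3, concentrate cold
Reagents that add atoms: methanol, CO
Why: Chemoselective borohydride reduction of the ester beside the carboxylate (RCO2Li is inert), then Fischer esterification, exchanges the two arms of the glutarate, so the (R) half-ester should give the (S) hydroxy ester without touching C3; excess methanol and neutralization before concentration keep the δ-hydroxy ester from lactonizing.

Step 4
Reactants: 8 methyl (3S)-5-hydroxy-3-methylpentanoate
Product: 9 methyl (3S)-3-methyl-5-oxopentanoate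
Conditions: TEMPO (cat.), PhI(OAc)2, CH2Cl2, rt
Reagents that add atoms: none
Why: TEMPO/PhI(OAc)2 oxidation of the primary alcohol stops at the aldehyde and leaves the ester and the non-enolizable β-stereocentre unchanged.

Step 5
Reactants: 9 methyl (3S)-3-methyl-5-oxopentanoate
Product: 10 methyl (3S)-3-methylhex-5-ynoate
Conditions: dimethyl (1-diazo-2-oxopropyl)phosphonate, K2CO3, MeOH, 0 °C to rt
Reagents that add atoms: dimethyl (1-diazo-2-oxopropyl)phosphonate, COP(=O)(OC)C(=[N+]=[N-])C(C)=O
Why: Ohira–Bestmann (Seyferth–Gilbert) homologation converts the aldehyde into the terminal alkyne with one added carbon (the future C9); the methyl ester is unchanged in methanol and C3 lies β to the reacting carbon.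

Step 6
Reactants: 5 3-[(1R)-2,6,6-trimethylcyclohex-2-en-1-yl]propanoic acid, 10 methyl (3S)-3-methylhex-5-ynoate
Product: 12 methyl (3S)-3-methyl-7-oxo-9-[(1R)-2,6,6-trimethylcyclohex-2-en-1-yl]non-5-ynoate, via acid chloride 11 (not isolated)
Conditions: (COCl)2, DMF (cat.), CH2Cl2, 0 °C, then evaporation; 10, PdCl2(PPh3)2 (cat.), CuI (cat.), Et3N, THF, rt
Reagents that add atoms: none
Why: Acyl Sonogashira coupling of the acid chloride with the terminal alkyne forms the C8–C9 bond at room temperature, tolerates the ester, and should be too mild to isomerize the ynone or the ring A alkene; no stereocentre is formed.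

Step 7
Reactants: 12 methyl (3S)-3-methyl-7-oxo-9-[(1R)-2,6,6-trimethylcyclohex-2-en-1-yl]non-5-ynoate
Product: 13 methyl (5R,10S,13S,9(11)Z)-8-oxo-17-norlabda-1,9(11)-dien-15-oate
Conditions: Pd(OAc)2 (10 mol%), N,N'-bis(benzylidene)ethylenediamine (20 mol%), toluene, 70 °C
Reagents that add atoms: none
Why: Divalent palladium binds the electron-poor alkyne and the C1=C10 alkene, C9 (the alkyne carbon next to the C8 carbonyl, where palladium sits in either the hydropalladation or the palladacycle pathway) adds to C10 with palladium going to C1, and β-hydride elimination of H-2 with C11–H formation releases the 1,4-diene, a net intramolecular Alder-ene reaction; the closest known reaction type is the palladium-catalysed cycloisomerization of 1,6- and 1,7-enynes, including cases that build a quaternary carbon on a methyl-substituted cyclohexene. Ring B closes in the 6-exo-trig mode with respect to the C1=C10 bond, since the 7-endo alternative would place palladium on the tertiary C10. The only new stereocentre, C10, is controlled by C5: the C6–C7–C8 chain sits pseudoaxially on ring A to avoid the C20 methyl and the C4 gem-dimethyl group, so C9 can reach only the alkene face that carries C6, and ring B should be cis-fused (H-5 and C20 on the same face). The step needs cyclization to outrun isomerization of the ynone to a conjugated dienone (which would erase C13), for which the phosphine-free diimine ligand and neutral medium are chosen, and it needs one direction of β-hydride elimination, secured because C10 is quaternary and only H-2 is syn to palladium. The exocyclic C9=C11 bond should form Z (H-11 cis to C10), the only geometry free of allylic strain against C10, and it is removed in step 9.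

Step 8
Reactants: 13 methyl (5R,10S,13S,9(11)Z)-8-oxo-17-norlabda-1,9(11)-dien-15-oate
Product: 14 methyl (5R,8R,10S,13S,9(11)Z)-8-hydroxylabda-1,9(11)-dien-15-oate
Conditions: MeLi, CeCl3, THF, −78 °C; aq. NH4Cl
Reagents that add atoms: methyllithium, [Li]C
Why: Organocerium 1,2-addition (non-basic, ketone over ester) to the C8 carbonyl: in the cis-fused bicycle ring A is folded under the α face of ring B and, in the favoured chair form with C1 axial on ring B, screens that face, so CH3 should enter from the convex β face and set 8β-CH3/8α-OH (8R).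

Step 9
Reactants: 14 methyl (5R,8R,10S,13S,9(11)Z)-8-hydroxylabda-1,9(11)-dien-15-oate
Product: 15 methyl (5R,8R,9R,10S,13S)-8-hydroxylabdan-15-oate
Conditions: H2 (1 atm), [Ir(cod)(PCy3)(py)]PF6 (5 mol%), CH2Cl2, rt
Reagents that add atoms: none
Why: Hydroxyl-directed homogeneous hydrogenation: coordination of the 8α-hydroxyl to the cationic iridium centre should deliver hydrogen to the α face of the exocyclic C9=C11 bond, placing H-9 syn to the hydroxyl and the side chain β (9R), while the C1=C2 bond is saturated in the same operation without creating a stereocentre.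

Step 10
Reactants: 15 methyl (5R,8R,9R,10S,13S)-8-hydroxylabdan-15-oate
Product: 16 (5R,8R,9R,10S,13S)-8-hydroxylabdan-15-oic acid
Conditions: LiOH, THF/MeOH/H2O, rt; then HCl to pH 3
Reagents that add atoms: lithium hydroxide, [Li+].[OH-]
Why: Saponification of the unhindered methyl ester; the tertiary alcohol and all stereocentres (none α to the carboxyl) are unaffected.

Step 11
Reactants: 16 (5R,8R,9R,10S,13S)-8-hydroxylabdan-15-oic acid
Product: 18 (5R,8R,9R,10S,13S)-8-acetoxylabdan-15-oic acid, via mixed acetic anhydride 17 (not isolated)
Conditions: AcCl, N,N-dimethylaniline, CH2Cl2, 0 to 40 °C; then aq. NaHCO3/THF, rt; then HCl to pH 3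
Reagents that add atoms: acetyl chloride, CC(Cl)=O
Why: O-Acylation of a hindered tertiary alcohol with acetyl chloride and a weak amine base (the usual conditions for tertiary labdane 8-ols) keeps the C8–O bond intact and so retains configuration; the carboxyl group is acetylated as a mixed anhydride that the bicarbonate work-up hydrolyses back to the acid.

**Compound list**

1 | (R)-α-ionone, (3E)-4-[(1R)-2,6,6-trimethylcyclohex-2-en-1-yl]but-3-en-2-one | CC1=CCCC(C)(C)[C@H]1/C=C/C(C)=O | starting material
2 | triethyl({(2Z)-4-[(1R)-2,6,6-trimethylcyclohex-2-en-1-yl]but-2-en-2-yl}oxy)silane (Z expected from the s-cis enone; not isolated) | CC1=CCCC(C)(C)[C@H]1C/C=C(/C)O[Si](CC)(CC)CC | intermediate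
3 | (R)-dihydro-α-ionone, 4-[(1R)-2,6,6-trimethylcyclohex-2-en-1-yl]butan-2-one | CC1=CCCC(C)(C)[C@H]1CCC(C)=O | intermediate
4 | 1,1,1-trichloro-4-[(1R)-2,6,6-trimethylcyclohex-2-en-1-yl]butan-2-one (not isolated) | CC1=CCCC(C)(C)[C@H]1CCC(=O)C(Cl)(Cl)Cl | intermediate
5 | 3-[(1R)-2,6,6-trimethylcyclohex-2-en-1-yl]propanoic acid | CC1=CCCC(C)(C)[C@H]1CCC(O)=O | intermediate
6 | methyl hydrogen (R)-3-methylglutarate, (3R)-5-methoxy-3-methyl-5-oxopentanoic acid | OC(=O)C[C@@H](C)CC(=O)OC | starting material
7 | (3S)-5-hydroxy-3-methylpentanoic acid (not isolated) | OC(=O)C[C@@H](C)CCO | intermediate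
8 | methyl (3S)-5-hydroxy-3-methylpentanoate | COC(=O)C[C@@H](C)CCO | intermediate
9 | methyl (3S)-3-methyl-5-oxopentanoate | COC(=O)C[C@@H](C)CC=O | intermediate
10 | methyl (3S)-3-methylhex-5-ynoate | COC(=O)C[C@@H](C)CC#C | intermediate
11 | 3-[(1R)-2,6,6-trimethylcyclohex-2-en-1-yl]propanoyl chloride (not isolated) | CC1=CCCC(C)(C)[C@H]1CCC(Cl)=O | intermediate
12 | methyl (3S)-3-methyl-7-oxo-9-[(1R)-2,6,6-trimethylcyclohex-2-en-1-yl]non-5-ynoate | CC1=CCCC(C)(C)[C@H]1CCC(=O)C#CC[C@H](C)CC(=O)OC | intermediate
13 | methyl (5R,10S,13S,9(11)Z)-8-oxo-17-norlabda-1,9(11)-dien-15-oate (cis-fused, H-5 and CH3-20 β) | O=C1CC[C@@H]2C(C)(C)CC=C[C@]2(C)/C1=C/C[C@H](C)CC(=O)OC | intermediate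
14 | methyl (5R,8R,10S,13S,9(11)Z)-8-hydroxylabda-1,9(11)-dien-15-oate (8α-OH, 8β-CH3) | O[C@]1(C)CC[C@@H]2C(C)(C)CC=C[C@]2(C)/C1=C/C[C@H](C)CC(=O)OC | intermediate
15 | methyl (5R,8R,9R,10S,13S)-8-hydroxylabdan-15-oate | O[C@]1(C)CC[C@@H]2C(C)(C)CCC[C@]2(C)[C@H]1CC[C@H](C)CC(=O)OC | intermediate
16 | (5R,8R,9R,10S,13S)-8-hydroxylabdan-15-oic acid | O[C@]1(C)CC[C@@H]2C(C)(C)CCC[C@]2(C)[C@H]1CC[C@H](C)CC(O)=O | intermediate
17 | acetic (5R,8R,9R,10S,13S)-8-acetoxylabdan-15-oic anhydride (not isolated) | CC(=O)O[C@]1(C)CC[C@@H]2C(C)(C)CCC[C@]2(C)[C@H]1CC[C@H](C)CC(=O)OC(C)=O | intermediate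
18 | (5R,8R,9R,10S,13S)-8-acetoxylabdan-15-oic acid, (3S)-5-[(1R,2R,4aR,8aS)-2-acetoxy-2,5,5,8a-tetramethyldecahydronaphthalen-1-yl]-3-methylpentanoic acid | CC(=O)O[C@]1(C)CC[C@@H]2C(C)(C)CCC[C@]2(C)[C@H]1CC[C@H](C)CC(=O)O | target

**Step count and risks**

Total steps: 11. Longest linear sequence: 9 steps (6 to 18 through steps 3–11); the ring A branch (1 to 5, steps 1–2) joins at step 6.

Steps most likely to fail:

1. Step 7 (ring closure). What may go wrong: the palladium intermediate may fail to insert the hindered trisubstituted C1=C10 alkene, and the ynone is then consumed by isomerization to a conjugated dienone (with loss of C13) or by oligomerization. Fallback, setting out from 12 and returning at 13: the metal is fixed on C9 beforehand and the ring is closed by an intramolecular Heck reaction. Palladium-catalysed syn-hydrostannation of 12 (Bu3SnH, PdCl2(PPh3)2 cat., THF, 0 °C) should place tin on the carbon α to the ketone and give methyl (3S,5E)-3-methyl-7-oxo-6-(tributylstannyl)-9-[(1R)-2,6,6-trimethylcyclohex-2-en-1-yl]non-5-enoate F1. Iododestannylation (I2, CH2Cl2, 0 °C) gives the α-iodo enone methyl (3S,5E)-6-iodo-3-methyl-7-oxo-9-[(1R)-2,6,6-trimethylcyclohex-2-en-1-yl]non-5-enoate F2. A 6-exo Heck cyclization with a silver salt (Pd(OAc)2, PPh3, Ag2CO3, MeCN, 80 °C) should then form C9–C10 with the same cis delivery from C5 and β-hydride elimination towards C2, giving 13.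

2. Step 8 (methyl addition). What may go wrong: poor facial selectivity at the C8 carbonyl if both chair forms of the cis-fused ketone react, which would give the C8 epimer and, after step 9, the wrong C9 as well. Fallback, setting out from 3 and 10 and returning at 14: C8 is created before ring closure under catalyst control and the ketone stage is bypassed. Alkyne 10, metallated with Me2Zn, is added to methyl ketone 3 in the presence of Zn(salen) formed in the flask from Me2Zn and (R,R)- or (S,S)-N,N'-bis(3,5-di-tert-butylsalicylidene)cyclohexane-1,2-diamine (toluene, rt; the ligand enantiomer is chosen to favour the 7R alcohol). This should give methyl (3S,7R)-7-hydroxy-3,7-dimethyl-9-[(1R)-2,6,6-trimethylcyclohex-2-en-1-yl]non-5-ynoate F3. Catalyst control on a methyl alkyl ketone is expected to be incomplete, so the C8 epimer is removed after the next step, where it has become a ring diastereomer. Cycloisomerization of F3 (Pd2(dba)3·CHCl3, P(o-tol)3, AcOH, toluene, 60 °C) closes ring B at C9–C10 as in step 7 and gives 14 directly; steps 2 and 6 are then not needed.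

3. Step 11 (acetylation). What may go wrong: slow acylation of the tertiary, axially placed hydroxyl and competing acid-promoted dehydration towards the 7-ene or 8(17)-ene. Fallback, setting out from 15 and returning at 18: the acetate is introduced on the preformed alkoxide before the ester is cleaved. Deprotonation of 15 (KN(SiMe3)2, THF, −78 °C) and quenching of the alkoxide with Ac2O should give methyl (5R,8R,9R,10S,13S)-8-acetoxylabdan-15-oate F4 with no acid present. Selective cleavage of the unhindered methyl ester with Me3SnOH (1,2-dichloroethane, 80 °C), which should leave the hindered tertiary acetate, gives 18; step 10 is then omitted.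

Further compounds
F1 | step 7 | methyl (3S,5E)-3-methyl-7-oxo-6-(tributylstannyl)-9-[(1R)-2,6,6-trimethylcyclohex-2-en-1-yl]non-5-enoate | CC1=CCCC(C)(C)[C@H]1CCC(=O)/C(=C\C[C@H](C)CC(=O)OC)[Sn](CCCC)(CCCC)CCCC
F2 | step 7 | methyl (3S,5E)-6-iodo-3-methyl-7-oxo-9-[(1R)-2,6,6-trimethylcyclohex-2-en-1-yl]non-5-enoate | CC1=CCCC(C)(C)[C@H]1CCC(=O)/C(I)=C\C[C@H](C)CC(=O)OC
F3 | step 8 | methyl (3S,7R)-7-hydroxy-3,7-dimethyl-9-[(1R)-2,6,6-trimethylcyclohex-2-en-1-yl]non-5-ynoate | O[C@](C)(CC[C@@H]1C(C)(C)CCC=C1C)C#CC[C@H](C)CC(=O)OC
F4 | step 11 | methyl (5R,8R,9R,10S,13S)-8-acetoxylabdan-15-oate | CC(=O)O[C@]1(C)CC[C@@H]2C(C)(C)CCC[C@]2(C)[C@H]1CC[C@H](C)CC(=O)OC
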